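**Plan**
- Cut 1: the target is read as the oxidatively opened form of a dinaphtho[1,2-b:2',3'-d]furan. Re-closing the hydroxyquinone oxygen onto the neighbouring quinone carbonyl carbon gives naphthol 12, so a furan serves as a temporary ring.
- Cut 2 (key): in the phenol ring of 12, the C(OH)–C(benzo) bond and the C(CO2Me)–C(furan C-3) bond are cut together. This leads to diazo ketoester 9, an aroyl diazoacetate chain on C-3 of a 2-phenylnaphtho[2,3-b]furan-4,9-dione.
- Enabling feature: the furan C2=C3 bond holds the 2-phenyl ring cis to the C-3 side chain. After a 1,2-shift of furan C-3 onto the diazo carbon, the ketene carbon, the C3=C2 bond and the phenyl ipso–ortho bond form a hexatriene.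
- Cut 3: the furan comes from 2,3-dichloro-1,4-naphthoquinone and ethyl benzoylacetate.
- Forward order: furan ring (step 1), side chain (steps 2–4), new benzenoid ring by Wolff shift and 6π closure (step 5), oxidative opening of the furan to the biquinone (step 6).
- Stereochemistry: the target has no stereocentre; the one geometric demand (aryl cis to ketene) is met by the furan ring.

Key step: step 5

Remark: the target is drawn and made as the 3-hydroxy-1,4-quinone tautomer.

**Step 1**
Reactants: 1 2,3-dichloro-1,4-naphthoquinone; 2 ethyl benzoylacetate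
Product: 4 ethyl 4,9-dioxo-2-phenyl-4,9-dihydronaphtho[2,3-b]furan-3-carboxylate, via C-alkylated chloroquinone 3 (not isolated)
Conditions: K2CO3 (2.5 equiv), MeCN, reflux
Reagents that add atoms: none
Why: Addition–elimination of the β-ketoester carbanion at C-2 of the dichloroquinone, then O-cyclisation of the ketone enolate oxygen with loss of the second chloride, is the standard annulation to naphtho[2,3-b]furan-4,9-dione-3-carboxylates and places phenyl at C-2 and the ester at C-3.

**Step 2**
Reactants: 4 ethyl 4,9-dioxo-2-phenyl-4,9-dihydronaphtho[2,3-b]furan-3-carboxylate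
Product: 5 4,9-dioxo-2-phenyl-4,9-dihydronaphtho[2,3-b]furan-3-carboxylic acid
Conditions: conc. H2SO4/AcOH/H2O, 100 °C
Reagents that add atoms: water, O
Why: Acid-catalysed ester hydrolysis should cleave the hindered ester without exposing the quinone to hydroxide, and the electron-poor furan-3-carboxylic acid should resist decarboxylation.

**Step 3**
Reactants: 5 4,9-dioxo-2-phenyl-4,9-dihydronaphtho[2,3-b]furan-3-carboxylic acid
Product: 8 methyl 3-(4,9-dioxo-2-phenyl-4,9-dihydronaphtho[2,3-b]furan-3-yl)-3-oxopropanoate, via acyl imidazolide 6 (not isolated), via acylmalonic half acid 7 (not isolated)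
Conditions: CDI, THF, rt; then MgCl2, KO2CCH2CO2Me, THF, 50 °C; aq. HCl work-up
Reagents that add atoms: potassium methyl malonate, [K+].[O-]C(=O)CC(=O)OC
Why: Masamune–Brooks decarboxylative Claisen condensation: the magnesium malonate half-ester is C-acylated by the imidazolide under nearly neutral conditions that the quinone tolerates, and the chelated half acid loses CO2 on work-up.

**Step 4**
Reactants: 8 methyl 3-(4,9-dioxo-2-phenyl-4,9-dihydronaphtho[2,3-b]furan-3-yl)-3-oxopropanoate
Product: 9 methyl 2-diazo-3-(4,9-dioxo-2-phenyl-4,9-dihydronaphtho[2,3-b]furan-3-yl)-3-oxopropanoate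
Conditions: p-ABSA, Et3N, MeCN, 0 °C to rt
Reagents that add atoms: 4-acetamidobenzenesulfonyl azide (p-ABSA), CC(=O)Nc1ccc(cc1)S(=O)(=O)N=[N+]=[N-]
Why: Regitz diazo transfer to the doubly activated methylene of an aroylacetate is reliable, and the fully substituted quinone double bond offers the azide no site for cycloaddition.

**Step 5**
Reactants: 9 methyl 2-diazo-3-(4,9-dioxo-2-phenyl-4,9-dihydronaphtho[2,3-b]furan-3-yl)-3-oxopropanoate
Product: 12 methyl 5-hydroxy-7,12-dioxo-7,12-dihydrodinaphtho[1,2-b:2',3'-d]furan-6-carboxylate, via hetaryl(methoxycarbonyl)ketene 10 (not isolated), via 4a-H cyclohexadienone 11 (not isolated)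
Conditions: 1,2-dichlorobenzene (0.01 M, argon, dry), 160 °C, sealed tube
Reagents that add atoms: none
Why: Thermal loss of N2 with a concerted 1,2-shift of the furan-3-yl group from the ketone carbon to the diazo carbon (Wolff rearrangement) should give ketene 10 and form the C(CO2Me)–C(furan C-3) bond; the ketene carbon, the furan C3=C2 bond and the ipso–ortho bond of the 2-phenyl group then close to 11, forming the C(=O)–C(aryl) bond, and enolisation gives naphthol 12. The closest known reaction type is the Wolff rearrangement/ketene electrocyclisation aromatic annulation of unsaturated and biaryl α-diazo ketones to naphthols and phenanthrols (the Danheiser benzannulation in intramolecular form). The one new six-membered carbocycle closes by a thermal disrotatory 6π-electrocyclisation, formally a 6-endo attack of the phenyl ortho carbon on the ketene carbon. No stereocentre results, since the sp3 carbon of 11 is lost on rearomatisation. The step needs migration of the hetaryl group and not of methoxy, which is the normal preference of aroyl diazoacetates, and it needs ring closure to outrun ketene dimerisation, which the furan-enforced cis arrangement of phenyl and ketene and the high dilution should secure. The two ortho carbons of the phenyl ring are equivalent, so no regiochemical question arises, and heat is preferred to light because the quinone chromophore would compete for photons.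

**Step 6**
Reactants: 12 methyl 5-hydroxy-7,12-dioxo-7,12-dihydrodinaphtho[1,2-b:2',3'-d]furan-6-carboxylate
Product: 14 methyl 3-(3-hydroxy-1,4-dioxo-1,4-dihydronaphthalen-2-yl)-1,4-dioxo-1,4-dihydronaphthalene-2-carboxylate, via 13a-hydroxy hemiketal 13 (not isolated)
Conditions: (NH4)2Ce(NO3)6 (2.2 equiv), MeCN/H2O, 0 °C to rt
Reagents that add atoms: water, O
Why: Two-electron oxidation of the para-oxygenated 1-naphthol by tetravalent cerium, water capture at the oxygen-bearing para carbon (C-13a) and collapse of hemiketal 13 with expulsion of the hydroxyquinone enol is the standard oxidative cleavage of 4-alkoxy- and 4-aryloxy-1-naphthols to 1,4-naphthoquinones, and here it opens the temporary furan and frees the hydroxyl.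

**Compound list**
1 | 2,3-dichloro-1,4-naphthoquinone | O=C1C(Cl)=C(Cl)C(=O)c2ccccc12 | starting material
2 | ethyl benzoylacetate (ethyl 3-oxo-3-phenylpropanoate) | CCOC(=O)CC(=O)c1ccccc1 | starting material
3 | ethyl 2-(3-chloro-1,4-dioxo-1,4-dihydronaphthalen-2-yl)-3-oxo-3-phenylpropanoate | CCOC(=O)C(C(=O)c1ccccc1)C1=C(Cl)C(=O)c2ccccc2C1=O | intermediate
4 | ethyl 4,9-dioxo-2-phenyl-4,9-dihydronaphtho[2,3-b]furan-3-carboxylate | CCOC(=O)c1c(-c2ccccc2)oc2c1C(=O)c1ccccc1C2=O | intermediate
5 | 4,9-dioxo-2-phenyl-4,9-dihydronaphtho[2,3-b]furan-3-carboxylic acid | OC(=O)c1c(-c2ccccc2)oc2c1C(=O)c1ccccc1C2=O | intermediate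
6 | 3-(imidazol-1-ylcarbonyl)-2-phenylnaphtho[2,3-b]furan-4,9-dione | O=C(n1ccnc1)c1c(-c2ccccc2)oc2c1C(=O)c1ccccc1C2=O | intermediate
7 | 2-(methoxycarbonyl)-3-(4,9-dioxo-2-phenyl-4,9-dihydronaphtho[2,3-b]furan-3-yl)-3-oxopropanoic acid (present as its magnesium chelate) | COC(=O)C(C(O)=O)C(=O)c1c(-c2ccccc2)oc2c1C(=O)c1ccccc1C2=O | intermediate
8 | methyl 3-(4,9-dioxo-2-phenyl-4,9-dihydronaphtho[2,3-b]furan-3-yl)-3-oxopropanoate | COC(=O)CC(=O)c1c(-c2ccccc2)oc2c1C(=O)c1ccccc1C2=O | intermediate
9 | methyl 2-diazo-3-(4,9-dioxo-2-phenyl-4,9-dihydronaphtho[2,3-b]furan-3-yl)-3-oxopropanoate | COC(=O)C(=[N+]=[N-])C(=O)c1c(-c2ccccc2)oc2c1C(=O)c1ccccc1C2=O | intermediate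
10 | methyl 2-(4,9-dioxo-2-phenyl-4,9-dihydronaphtho[2,3-b]furan-3-yl)-3-oxoprop-2-enoate (ketene) | COC(=O)C(=C=O)c1c(-c2ccccc2)oc2c1C(=O)c1ccccc1C2=O | intermediate
11 | methyl 5,7,12-trioxo-4a,5,7,12-tetrahydrodinaphtho[1,2-b:2',3'-d]furan-6-carboxylate (racemic) | COC(=O)C1=C2C(=C3C=CC=CC3C1=O)OC1=C2C(=O)c2ccccc2C1=O | intermediate
12 | methyl 5-hydroxy-7,12-dioxo-7,12-dihydrodinaphtho[1,2-b:2',3'-d]furan-6-carboxylate | COC(=O)c1c(O)c2ccccc2c2oc3c(c12)C(=O)c1ccccc1C3=O | intermediate
13 | methyl 13a-hydroxy-5,7,12-trioxo-5,7,12,13a-tetrahydrodinaphtho[1,2-b:2',3'-d]furan-6-carboxylate (racemic) | COC(=O)C1=C2C(O)(OC3=C2C(=O)c2ccccc2C3=O)c2ccccc2C1=O | intermediate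
14 | methyl 3-(3-hydroxy-1,4-dioxo-1,4-dihydronaphthalen-2-yl)-1,4-dioxo-1,4-dihydronaphthalene-2-carboxylate | COC(=O)C1=C(C2=C(O)C(=O)c3ccccc3C2=O)C(=O)c2ccccc2C1=O | target

**Step count and risks**
Total step count: 6. Longest linear sequence: 6 steps.

Steps most likely to fail:

1. Step 5. The ketene may be lost to dimerisation or to capture by traces of water before it closes, or the electron-poor furanyl group may migrate too slowly, so that the carbene is diverted to the neighbouring quinone carbonyl oxygen. The fallback sets out from compound 1 and returns at compound 12, and builds the furan last instead of the phenol ring. Compound 1 would be heated under argon in pyridine with commercial methyl 1,4-dihydroxy-2-naphthoate F1. Addition–elimination through C-3 of the naphthalenediol should give methyl 3-(3-chloro-1,4-dioxo-1,4-dihydronaphthalen-2-yl)-1,4-dihydroxy-2-naphthoate F2. Its 4-hydroxyl should then displace the second chloride and close the furan to 12, as in the classical annulation of naphthols with dichloronaphthoquinone.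

2. Step 6. The electron-poor naphthol may be oxidised too slowly, or the hydroxyquinone formed may be degraded by excess oxidant in water. The fallback sets out from compound 12 and returns at compound 14, and separates oxidation from hydrolysis. Oxidation with PhI(OAc)2 in methanol at 0 °C should stop at the quinone monoketal, methyl 13a-methoxy-5,7,12-trioxo-5,7,12,13a-tetrahydrodinaphtho[1,2-b:2',3'-d]furan-6-carboxylate F3. After isolation, F3 would be hydrolysed with dilute aqueous acid in THF, which should open the furan to 14.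

3. Step 2. Hydrolysis of the ester, flanked by the 2-phenyl group and the peri carbonyl, may stall, and forcing acid may erode material. The fallback sets out from compound 1 and returns at compound 5, and replaces hydrolysis by acidolysis of a tert-butyl ester. Compound 1 and tert-butyl benzoylacetate F4 under the conditions of step 1 should give, through tert-butyl 2-(3-chloro-1,4-dioxo-1,4-dihydronaphthalen-2-yl)-3-oxo-3-phenylpropanoate F5, the ester tert-butyl 4,9-dioxo-2-phenyl-4,9-dihydronaphtho[2,3-b]furan-3-carboxylate F6. F6 would be cleaved with CF3CO2H in CH2Cl2 at rt to acid 5.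

**Further compounds**
F1 | step 5 | methyl 1,4-dihydroxy-2-naphthoate | COC(=O)c1cc(O)c2ccccc2c1O
F2 | step 5 | methyl 3-(3-chloro-1,4-dioxo-1,4-dihydronaphthalen-2-yl)-1,4-dihydroxy-2-naphthoate | COC(=O)c1c(O)c2ccccc2c(O)c1C1=C(Cl)C(=O)c2ccccc2C1=O
F3 | step 6 | methyl 13a-methoxy-5,7,12-trioxo-5,7,12,13a-tetrahydrodinaphtho[1,2-b:2',3'-d]furan-6-carboxylate | COC(=O)C1=C2C(OC)(OC3=C2C(=O)c2ccccc2C3=O)c2ccccc2C1=O
F4 | step 2 | tert-butyl benzoylacetate | CC(C)(C)OC(=O)CC(=O)c1ccccc1
F5 | step 2 | tert-butyl 2-(3-chloro-1,4-dioxo-1,4-dihydronaphthalen-2-yl)-3-oxo-3-phenylpropanoate | CC(C)(C)OC(=O)C(C(=O)c1ccccc1)C1=C(Cl)C(=O)c2ccccc2C1=O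
F6 | step 2 | tert-butyl 4,9-dioxo-2-phenyl-4,9-dihydronaphtho[2,3-b]furan-3-carboxylate | CC(C)(C)OC(=O)c1c(-c2ccccc2)oc2c1C(=O)c1ccccc1C2=O
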